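**Retrosynthetic overview**

- The four-carbon chain C2–C3–C4–C5 of the lactone is treated as a 2-oxy-2,3-dimethylsuccinic acid. The strategy rests on this feature: lactone C3 and C4 each carry a CH2 bonded to the same 4-hydroxy-3-methoxyphenyl ring, and each of these benzylic carbons lies β to one carboxyl-level carbon (C2 and C5).
- Both benzylic C–aryl bonds are therefore made in one operation, by palladium-catalysed arylation of the two methyl groups of a (2S,3R)-2-benzyloxy-2,3-dimethylsuccinic bis(quinolin-8-yl)amide with O-benzyl-4-iodoguaiacol.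
- The diamide comes from the anti aldol of methyl pyruvate with a propanethioate silyl ketene acetal (sets both stereocentres), neutral O-benzylation and a double aluminium-amide aminolysis.
- The only ring, the lactone, is closed last. The less hindered amide is reduced to the C5 alcohol, which displaces the second auxiliary at C2; hydrogenolysis then frees the three hydroxyl groups.

Key step: step 6

Assumption: the Ph-pybox complex of Sn(OTf)2 is taken to deliver the anti adduct; the ligand enantiomer that gives the (2S,3R) configuration is chosen by trial.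

**Route**

Step 1
Reactants: 1 S-tert-butyl propanethioate
Product: 3 (Z)-1-(tert-butylsulfanyl)-1-(trimethylsilyloxy)prop-1-ene, via lithium thioester enolate 2 (not isolated)
Conditions: LiN(iPr)2 (1.1 equiv), THF, −78 °C; Me3SiCl (1.2 equiv), −78 °C to rt; distillation
Reagents that add atoms: chlorotrimethylsilane, C[Si](C)(C)Cl
Why: Kinetic deprotonation of the thioester through a closed transition state gives the enolate with methyl trans to oxygen, and O-silylation (silyl ketene acetal formation) fixes this geometry as the (Z)-ketene thioacetal.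

Step 2
Reactants: 3 (Z)-1-(tert-butylsulfanyl)-1-(trimethylsilyloxy)prop-1-ene; 4 methyl pyruvate
Product: 6 methyl (2S,3R)-4-(tert-butylsulfanyl)-2-hydroxy-2,3-dimethyl-4-oxobutanoate, via trimethylsilyl ether of the adduct 5 (not isolated)
Conditions: Sn(OTf)2 (10 mol%), Ph-pybox (12 mol%, enantiomer chosen for the configuration of 6), CH2Cl2, −78 °C; then 1 M HCl, THF, rt
Reagents that add atoms: none
Why: Catalytic enantioselective Mukaiyama aldol addition in which the pyruvate chelates the divalent tin centre through both carbonyl oxygens, the pybox ligand leaves one ketone face open and so sets C2, the open transition state places the nucleophile methyl anti to the hydroxyl and so sets C3, and mild acid removes the transferred silyl group.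

Step 3
Reactants: 6 methyl (2S,3R)-4-(tert-butylsulfanyl)-2-hydroxy-2,3-dimethyl-4-oxobutanoate
Product: 7 methyl (2S,3R)-2-(benzyloxy)-4-(tert-butylsulfanyl)-2,3-dimethyl-4-oxobutanoate
Conditions: 2-benzyloxy-1-methylpyridinium triflate (3 equiv), MgO (3 equiv), PhCF3, 85 °C
Reagents that add atoms: 2-benzyloxy-1-methylpyridinium triflate, C[n+]1ccccc1OCc1ccccc1.[O-]S(=O)(=O)C(F)(F)F
Why: Dudley benzylation, in which the pyridinium salt ionises thermally to a benzyl cation equivalent that the tertiary hydroxyl captures under neutral buffered conditions, so no alkoxide forms and retro-aldol cleavage, elimination and C3 epimerisation have no pathway.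

Step 4
Reactants: 7 methyl (2S,3R)-2-(benzyloxy)-4-(tert-butylsulfanyl)-2,3-dimethyl-4-oxobutanoate; 8 quinolin-8-amine (two molecules incorporated)
Product: 10 (2S,3R)-2-(benzyloxy)-2,3-dimethyl-N1,N4-di(quinolin-8-yl)butanediamide, via C4 monoamide methyl ester 9 (not isolated)
Conditions: AlMe3 (5 equiv), 8 (5 equiv), toluene, 0 °C to rt; then 7, 90 °C; aq. potassium sodium tartrate (KNaC4H4O6)
Reagents that add atoms: none
Why: Weinreb aminolysis, in which the dimethylaluminium amide of quinolin-8-amine acylates first at the thioester and then, helped by chelation to the α-benzyloxy oxygen, at the hindered methyl ester, while any N-quinolinyl succinimide formed on the way is reopened by the same reagent to the same diamide.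

Step 5
Reactants: 11 4-iodo-2-methoxyphenol
Product: 12 1-(benzyloxy)-4-iodo-2-methoxybenzene
Conditions: BnBr (1.1 equiv), K2CO3 (1.5 equiv), acetone, reflux
Reagents that add atoms: benzyl bromide, BrCc1ccccc1
Why: Williamson ether synthesis of a phenoxide with a primary benzylic bromide.

Step 6
Reactants: 10 (2S,3R)-2-(benzyloxy)-2,3-dimethyl-N1,N4-di(quinolin-8-yl)butanediamide; 12 1-(benzyloxy)-4-iodo-2-methoxybenzene (two molecules incorporated)
Product: 15 (2S,3R)-2-(benzyloxy)-2,3-bis[4-(benzyloxy)-3-methoxybenzyl]-N1,N4-di(quinolin-8-yl)butanediamide, via C2-benzyl monoarylated diamide 13 (not isolated), via C3-benzyl monoarylated diamide 14 (not isolated)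
Conditions: Pd(OAc)2 (15 mol%), AgOAc (3.0 equiv), (BnO)2PO2H (30 mol%), 12 (3.0 equiv), t-AmylOH, 100 °C
Reagents that add atoms: none
Why: Each quinolin-8-yl amide, once deprotonated, holds divalent palladium through its two nitrogens, acetate-assisted concerted metalation–deprotonation then cleaves a C–H bond of the methyl group β to that amide through a five-membered palladacycle, oxidative addition of 12 gives tetravalent palladium, C–C reductive elimination forms the benzylic C–aryl bond and AgOAc takes up iodide to return Pd(OAc)2, the cycle running once at each methyl group by way of 13 and 14. The closest known reaction type is the 8-aminoquinoline-directed β-methyl C(sp3)–H arylation of O-protected lactic amides and of 2-methylalkanoic amides with electron-rich aryl iodides. No ring is closed and no stereocentre is formed, and the two centres from the aldol step are carried through because C2 is fully substituted and the C3–H bond is not acidified enough for the carboxylate base to remove it. Site selectivity for the two methyl groups over the C3 methine, the ether CH2 and the more remote positions is needed, and it is secured because only the methyl C–H bonds reach palladium through an unstrained five-membered palladacycle. One aryl group per methyl is needed as well, which rests on the slower palladation of the new, neopentyl-like benzylic CH2 groups and on the limited excess of 12. The phosphoric acid additive reprotonates the second amidate, so that a substrate molecule binding one palladium through both auxiliaries is returned to the cycle.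

Step 7
Reactants: 15 (2S,3R)-2-(benzyloxy)-2,3-bis[4-(benzyloxy)-3-methoxybenzyl]-N1,N4-di(quinolin-8-yl)butanediamide
Product: 16 (2S,3R)-2-(benzyloxy)-2,3-bis[4-(benzyloxy)-3-methoxybenzyl]-N4-(tert-butoxycarbonyl)-N1,N4-di(quinolin-8-yl)butanediamide
Conditions: Boc2O (1.3 equiv), DMAP (0.2 equiv), MeCN, rt
Reagents that add atoms: di-tert-butyl dicarbonate, CC(C)(C)OC(=O)OC(=O)OC(C)(C)C
Why: Amide N-acylation (Boc activation), which should occur at the amide on the tertiary carbon C3 because the amide on the fully substituted carbon C2 is shielded by the benzyloxy group and two branches, with the limited charge of Boc2O holding the reaction at one carbamate.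

Step 8
Reactants: 16 (2S,3R)-2-(benzyloxy)-2,3-bis[4-(benzyloxy)-3-methoxybenzyl]-N4-(tert-butoxycarbonyl)-N1,N4-di(quinolin-8-yl)butanediamide
Product: 18 (2S,3S)-2-(benzyloxy)-2,3-bis[4-(benzyloxy)-3-methoxybenzyl]-4-hydroxy-N-(quinolin-8-yl)butanamide, via C4 aldehyde 17 (not isolated)
Conditions: LiBH4 (3 equiv), THF, 0 °C to rt; aq. NH4Cl
Reagents that add atoms: none
Why: Hydride reduction of an N-acyl carbamate, in which the twisted N-Boc amide carbonyl takes up hydride, collapses to the aldehyde with loss of the carbamate anion and is reduced on to the primary alcohol, while the untouched secondary amide and both stereocentres are inert to LiBH4 at this temperature.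

Step 9
Reactants: 18 (2S,3S)-2-(benzyloxy)-2,3-bis[4-(benzyloxy)-3-methoxybenzyl]-4-hydroxy-N-(quinolin-8-yl)butanamide
Product: 19 (3S,4S)-3-(benzyloxy)-3,4-bis[4-(benzyloxy)-3-methoxybenzyl]oxolan-2-one
Conditions: TsOH·H2O (1.5 equiv), toluene, 80 °C; aq. NaHCO3
Reagents that add atoms: none
Why: Acid-catalysed lactonisation by 5-exo-trig attack of the C4 hydroxyl on the protonated C1 amide, favoured by the substitution on the chain and by loss of quinolin-8-amine as its salt, which closes the lactone ring and removes the second auxiliary without touching either stereocentre.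

Step 10
Reactants: 19 (3S,4S)-3-(benzyloxy)-3,4-bis[4-(benzyloxy)-3-methoxybenzyl]oxolan-2-one
Product: 21 (3S,4S)-3-hydroxy-3,4-bis(4-hydroxy-3-methoxybenzyl)oxolan-2-one, via diphenol tertiary benzyl ether 20 (not isolated)
Conditions: H2 (1 atm), Pd(OH)2/C, EtOAc/EtOH, rt
Reagents that add atoms: none
Why: Catalytic hydrogenolysis cleaves the two aryl benzyl ethers and then the tertiary alkyl benzyl ether, while the lactone, the aryl methyl ethers and the benzylic C–C bonds are inert and no stereocentre is touched.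

**Compound list**

1 | S-tert-butyl propanethioate | CCC(=O)SC(C)(C)C | starting material
2 | lithium (Z)-1-(tert-butylsulfanyl)prop-1-en-1-olate | C/C=C(/[O-])SC(C)(C)C.[Li+] | intermediate
3 | (Z)-1-(tert-butylsulfanyl)-1-(trimethylsilyloxy)prop-1-ene | C/C=C(/O[Si](C)(C)C)SC(C)(C)C | intermediate
4 | methyl pyruvate | COC(=O)C(C)=O | starting material
5 | methyl (2S,3R)-4-(tert-butylsulfanyl)-2,3-dimethyl-4-oxo-2-(trimethylsilyloxy)butanoate | COC(=O)[C@@](C)(O[Si](C)(C)C)[C@@H](C)C(=O)SC(C)(C)C | intermediate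
6 | methyl (2S,3R)-4-(tert-butylsulfanyl)-2-hydroxy-2,3-dimethyl-4-oxobutanoate | COC(=O)[C@@](C)(O)[C@@H](C)C(=O)SC(C)(C)C | intermediate
7 | methyl (2S,3R)-2-(benzyloxy)-4-(tert-butylsulfanyl)-2,3-dimethyl-4-oxobutanoate | COC(=O)[C@@](C)(OCc1ccccc1)[C@@H](C)C(=O)SC(C)(C)C | intermediate
8 | quinolin-8-amine | Nc1cccc2cccnc12 | starting material
9 | methyl (2S,3R)-2-(benzyloxy)-2,3-dimethyl-4-oxo-4-(quinolin-8-ylamino)butanoate | COC(=O)[C@@](C)(OCc1ccccc1)[C@@H](C)C(=O)Nc1cccc2cccnc12 | intermediate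
10 | (2S,3R)-2-(benzyloxy)-2,3-dimethyl-N1,N4-di(quinolin-8-yl)butanediamide | O=C(Nc1cccc2cccnc12)[C@@](C)(OCc1ccccc1)[C@@H](C)C(=O)Nc1cccc2cccnc12 | intermediate
11 | 4-iodo-2-methoxyphenol | COc1cc(I)ccc1O | starting material
12 | 1-(benzyloxy)-4-iodo-2-methoxybenzene | COc1cc(I)ccc1OCc1ccccc1 | intermediate
13 | (2S,3R)-2-(benzyloxy)-2-[4-(benzyloxy)-3-methoxybenzyl]-3-methyl-N1,N4-di(quinolin-8-yl)butanediamide | O=C(Nc1cccc2cccnc12)[C@@](Cc1ccc(OCc2ccccc2)c(OC)c1)(OCc1ccccc1)[C@@H](C)C(=O)Nc1cccc2cccnc12 | intermediate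
14 | (2S,3R)-2-(benzyloxy)-3-[4-(benzyloxy)-3-methoxybenzyl]-2-methyl-N1,N4-di(quinolin-8-yl)butanediamide | O=C(Nc1cccc2cccnc12)[C@@](C)(OCc1ccccc1)[C@@H](Cc1ccc(OCc2ccccc2)c(OC)c1)C(=O)Nc1cccc2cccnc12 | intermediate
15 | (2S,3R)-2-(benzyloxy)-2,3-bis[4-(benzyloxy)-3-methoxybenzyl]-N1,N4-di(quinolin-8-yl)butanediamide | O=C(Nc1cccc2cccnc12)[C@@](Cc1ccc(OCc2ccccc2)c(OC)c1)(OCc1ccccc1)[C@@H](Cc1ccc(OCc2ccccc2)c(OC)c1)C(=O)Nc1cccc2cccnc12 | intermediate
16 | (2S,3R)-2-(benzyloxy)-2,3-bis[4-(benzyloxy)-3-methoxybenzyl]-N4-(tert-butoxycarbonyl)-N1,N4-di(quinolin-8-yl)butanediamide | O=C(Nc1cccc2cccnc12)[C@@](Cc1ccc(OCc2ccccc2)c(OC)c1)(OCc1ccccc1)[C@@H](Cc1ccc(OCc2ccccc2)c(OC)c1)C(=O)N(C(=O)OC(C)(C)C)c1cccc2cccnc12 | intermediate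
17 | (2S,3R)-2-(benzyloxy)-2,3-bis[4-(benzyloxy)-3-methoxybenzyl]-4-oxo-N-(quinolin-8-yl)butanamide | O=C(Nc1cccc2cccnc12)[C@@](Cc1ccc(OCc2ccccc2)c(OC)c1)(OCc1ccccc1)[C@@H](Cc1ccc(OCc2ccccc2)c(OC)c1)C=O | intermediate
18 | (2S,3S)-2-(benzyloxy)-2,3-bis[4-(benzyloxy)-3-methoxybenzyl]-4-hydroxy-N-(quinolin-8-yl)butanamide | O=C(Nc1cccc2cccnc12)[C@@](Cc1ccc(OCc2ccccc2)c(OC)c1)(OCc1ccccc1)[C@@H](Cc1ccc(OCc2ccccc2)c(OC)c1)CO | intermediate
19 | (3S,4S)-3-(benzyloxy)-3,4-bis[4-(benzyloxy)-3-methoxybenzyl]oxolan-2-one | COc1cc(C[C@H]2COC(=O)[C@]2(OCc2ccccc2)Cc2ccc(OCc3ccccc3)c(OC)c2)ccc1OCc1ccccc1 | intermediate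
20 | (3S,4S)-3-(benzyloxy)-3,4-bis(4-hydroxy-3-methoxybenzyl)oxolan-2-one | COc1cc(C[C@H]2COC(=O)[C@]2(OCc2ccccc2)Cc2ccc(O)c(OC)c2)ccc1O | intermediate
21 | (3S,4S)-3-hydroxy-3,4-bis(4-hydroxy-3-methoxybenzyl)oxolan-2-one | COc1cc(C[C@H]2COC(=O)[C@]2(O)Cc2ccc(O)c(OC)c2)ccc1O | target

**Step count**

Total: 10 steps. Longest linear sequence: 9 steps (steps 1, 2, 3, 4, 6, 7, 8, 9, 10, from S-tert-butyl propanethioate).

**Steps most likely to fail**

Step 6. What may go wrong: capture of palladium by both amidates of one substrate molecule, stalling after the first arylation, a further arylation at a newly formed benzylic CH2, or epimerisation at C3 at 100 °C. Fallback: the two arylations are run as separate single-directed events. From 7, the thioester alone is aminolysed (8, AgO2CCF3, THF, rt) and the monoamide 9 is now isolated. With one auxiliary only, Pd(OAc)2/AgOAc and 12 (1.5 equiv) should arylate the C3 methyl to give methyl (2S,3R)-2-(benzyloxy)-3-[4-(benzyloxy)-3-methoxybenzyl]-2-methyl-4-oxo-4-(quinolin-8-ylamino)butanoate F1. Weinreb aminolysis of its ester (AlMe3, 8, toluene, 90 °C) gives 14, and a second arylation, now of the one remaining methyl group, returns to the route at 15.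

Step 7. What may go wrong: acylation at the wrong amide nitrogen or at both, or closure of the activated amide onto its neighbour, which would lead the hydride of step 8 to the wrong carbonyl. Fallback: the two carboxyl carbons are told apart by the tertiary hydroxyl instead of by hindrance.
- From 15, both amides are activated on purpose (Boc2O in excess, DMAP, MeCN, 60 °C) to (2S,3R)-2-(benzyloxy)-2,3-bis[4-(benzyloxy)-3-methoxybenzyl]-N1,N4-bis(tert-butoxycarbonyl)-N1,N4-di(quinolin-8-yl)butanediamide F2.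
- LiOH/H2O2 (THF/H2O, 0 °C to rt) cleaves both acyl carbamates to (2S,3R)-2-(benzyloxy)-2,3-bis[4-(benzyloxy)-3-methoxybenzyl]butanedioic acid F3.
- Hydrogenolysis (H2, Pd(OH)2/C) gives (2S,3R)-2-hydroxy-2,3-bis(4-hydroxy-3-methoxybenzyl)butanedioic acid F4.
- 2,2-Dimethoxypropane with TsOH ties the tertiary hydroxyl and the C1 acid into (2R)-2-[(4S)-4-(4-hydroxy-3-methoxybenzyl)-2,2-dimethyl-5-oxo-1,3-dioxolan-4-yl]-3-(4-hydroxy-3-methoxyphenyl)propanoic acid F5.
- BH3·SMe2 (THF, 0 °C) reduces the free acid to (5S)-5-(4-hydroxy-3-methoxybenzyl)-5-[(2S)-1-hydroxy-3-(4-hydroxy-3-methoxyphenyl)propan-2-yl]-2,2-dimethyl-1,3-dioxolan-4-one F6.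
- Acid (TsOH, CH2Cl2) then closes the lactone with loss of acetone and arrives at 21.

Step 4. What may go wrong: slow substitution at the neopentyl-like ester carbonyl, or epimerisation at C3 under the forcing conditions. Fallback: the hindered C1–N bond is made intramolecularly through the imide.
- From 7, hydrolysis (LiOH, THF/MeOH/H2O, 50 °C) gives (2S,3R)-2-(benzyloxy)-2,3-dimethylbutanedioic acid F7.
- Ac2O closes it to (3S,4R)-3-(benzyloxy)-3,4-dimethyloxolane-2,5-dione F8.
- 8 opens the anhydride at the less hindered carbonyl to (2S,3R)-2-(benzyloxy)-2,3-dimethyl-4-oxo-4-(quinolin-8-ylamino)butanoic acid F9.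
- Ac2O/NaOAc closes this to (3S,4R)-3-(benzyloxy)-3,4-dimethyl-1-(quinolin-8-yl)pyrrolidine-2,5-dione F10.
- One equivalent of the aluminium amide (AlMe3, 8, toluene, 60 °C) opens the imide at the less hindered carbonyl and rejoins the route at 10.

**Further compounds**

F1 | step 6 | methyl (2S,3R)-2-(benzyloxy)-3-[4-(benzyloxy)-3-methoxybenzyl]-2-methyl-4-oxo-4-(quinolin-8-ylamino)butanoate | COC(=O)[C@@](C)(OCc1ccccc1)[C@@H](Cc1ccc(OCc2ccccc2)c(OC)c1)C(=O)Nc1cccc2cccnc12
F2 | step 7 | (2S,3R)-2-(benzyloxy)-2,3-bis[4-(benzyloxy)-3-methoxybenzyl]-N1,N4-bis(tert-butoxycarbonyl)-N1,N4-di(quinolin-8-yl)butanediamide | O=C(N(C(=O)OC(C)(C)C)c1cccc2cccnc12)[C@@](Cc1ccc(OCc2ccccc2)c(OC)c1)(OCc1ccccc1)[C@@H](Cc1ccc(OCc2ccccc2)c(OC)c1)C(=O)N(C(=O)OC(C)(C)C)c1cccc2cccnc12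
F3 | step 7 | (2S,3R)-2-(benzyloxy)-2,3-bis[4-(benzyloxy)-3-methoxybenzyl]butanedioic acid | OC(=O)[C@@](Cc1ccc(OCc2ccccc2)c(OC)c1)(OCc1ccccc1)[C@@H](Cc1ccc(OCc2ccccc2)c(OC)c1)C(=O)O
F4 | step 7 | (2S,3R)-2-hydroxy-2,3-bis(4-hydroxy-3-methoxybenzyl)butanedioic acid | OC(=O)[C@@](Cc1ccc(O)c(OC)c1)(O)[C@@H](Cc1ccc(O)c(OC)c1)C(=O)O
F5 | step 7 | (2R)-2-[(4S)-4-(4-hydroxy-3-methoxybenzyl)-2,2-dimethyl-5-oxo-1,3-dioxolan-4-yl]-3-(4-hydroxy-3-methoxyphenyl)propanoic acid | CC1(C)OC(=O)[C@@](Cc2ccc(O)c(OC)c2)(O1)[C@@H](Cc1ccc(O)c(OC)c1)C(=O)O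
F6 | step 7 | (5S)-5-(4-hydroxy-3-methoxybenzyl)-5-[(2S)-1-hydroxy-3-(4-hydroxy-3-methoxyphenyl)propan-2-yl]-2,2-dimethyl-1,3-dioxolan-4-one | CC1(C)OC(=O)[C@@](Cc2ccc(O)c(OC)c2)(O1)[C@@H](Cc1ccc(O)c(OC)c1)CO
F7 | step 4 | (2S,3R)-2-(benzyloxy)-2,3-dimethylbutanedioic acid | OC(=O)[C@@](C)(OCc1ccccc1)[C@@H](C)C(=O)O
F8 | step 4 | (3S,4R)-3-(benzyloxy)-3,4-dimethyloxolane-2,5-dione | O=C1[C@@](C)(OCc2ccccc2)[C@@H](C)C(=O)O1
F9 | step 4 | (2S,3R)-2-(benzyloxy)-2,3-dimethyl-4-oxo-4-(quinolin-8-ylamino)butanoic acid | OC(=O)[C@@](C)(OCc1ccccc1)[C@@H](C)C(=O)Nc1cccc2cccnc12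
F10 | step 4 | (3S,4R)-3-(benzyloxy)-3,4-dimethyl-1-(quinolin-8-yl)pyrrolidine-2,5-dione | O=C1[C@@](C)(OCc2ccccc2)[C@@H](C)C(=O)N1c1cccc2cccnc12
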